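The earlier runs and the new flask come from a simulation from invented constants; the scatter is artificial.

**The question.** The operator of the east run gave me its readings and asked about that same flask, followed further.

| flask | substrate | capture agent | remark | time |
|---|---|---|---|---|
| east | 1 M (fed, over 4.0 h) | 0.10 M | the very flask that is asked about, followed so far; the fed solution adds 1.0 times the starting volume |  |
| flask | 1.0 M (fed, over 4.0 h) | 0.100 M | the fed solution adds 1.0 times the starting volume | 8.0 d |

- east (time / d: target / %): 0.0417: 14.4; 0.125: 37.4; 0.333: 39.4; 1.04: 39.3; 3.00: 39.0

(readings scatter by 0.5 percentage points)

- time, not beyond 8.0 d, at which the flask holds most target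
- the amount of target, in percent of the substrate charged, at that time
- earliest time at which at least nineteen twentieths of that best amount are there, in d
- latest time at which they still are, in d

- for target the crystals are counted in
- charges are per starting volume, the dose included; the dosed solution carries all of it
- as a solid, counted per litre of solution: crystals
- what may be going on: substrate <-> open intermediate; open intermediate -> target; target <-> isomer of the product; crystals <-> target; open intermediate + capture agent -> trapped intermediate
- percentages count the whole charge, also what has not yet gone in

**Bench rule.** I began with a bench rule: a dosed batch gives its plateau share of whatever has gone in. The plateau of the east run read 39.3% at 1.04 d. So the rule promised 29.5% at 3 h, with 75.0% fed. The reading there was 37.4%, which is 1.27 times the rule's figure and more than it. The rule broke during the feed: target per fraction fed read 49.9%, above the plateau. I read this as kinetic against thermodynamic control: target ran ahead of its later share.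

**Excess share.** So I took target over the fraction fed, minus the plateau. This read 18 percentage points at 1.001 h and 11 points at 3 h, a shrinkage by the factor 0.579 in 2.00 h. Dosing ended after half that span again, so I applied the square root of the factor. That gave an end-of-feed excess share of 8 points. It rests on two readings and carries their scatter. Added to the plateau, it put my peak at 47.3%, at the end of dosing, 4.0 h.

**The forecast.** The forecast gave 45% (41% to 48%) at 0.17 d (0.16 d to 0.22 d), lower than my peak. It opened the window at 0.155 d (0.13 d to 0.17 d) and shut it at 0.18 d (0.172 d to 0.3 d). It warned: “The peak itself was never measured, and crystals could blunt or prolong it, so the ranges are wide.”

**The flask.**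

    substrate ⇌ open intermediate (K = 0.730, k = 0.720 /min)
    open intermediate → target (k = 0.150 /min)
    target ⇌ isomer of the product (K = 1.50, k = 0.0130 /min)
    crystals ⇌ target, rate k4*(cs4 - [target]) while solid is left; crystals form when [target] > cs4 (solubility = 0.720 M, k = 0.950 /min)
    open intermediate + capture agent → trapped intermediate (k = 0.0450 /M/min)

The flask reached 48.5% at 0.174 d, and its window ran from 0.160 d to 0.193 d. Dissolved target and isomer of the product relaxed by their step alone with a half-life of 0.533 h, both ways together, far shorter than the 8.0 d allowed. At the end of the feed, 0.167 d, the flask held 47.8% of target against 39.3% at the longest time, an excess of 8.5 points where I had 8 points. The neighbour charged with 0.40 M of substrate reached 48.5% of target at its best and ended at 39.3%, so its best stood above its end by 9.2 points.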